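**Retrosynthetic overview**
1. The last bond made is the CH2 bridge between pyranone C3 and the one free carbon of the benzene ring, from 6-ethyl-4-hydroxy-5-methyl-2-pyranone, the prenylated (S)-2-methylbutanoylphloroglucinol and a one-carbon iminium salt.
2. The aromatic half comes from phloroglucinol by Friedel–Crafts acylation with (S)-2-methylbutanoyl chloride (the only stereocentre, bought) and mono-C-prenylation; the benzene ring is not built.
3. The plan rests on one feature of the fully substituted 2-pyranone ring: the enol-lactone bond O1–C6 and the carbon substituent at C5 lie on the neighbouring carbons C6 and C5, which can be the two carbons of an alkyne. C5–CH3 is cut back to C5–I and 4-OH to 4-OMe.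
4. Key disconnection: O1–C6 together with C5–I, by ICl-induced 6-endo-dig iodolactonisation of methyl (E)-3-methoxyhept-2-en-4-ynoate, itself made from pent-2-ynoic acid and a malonate half-ester followed by O-methylation.
5. Ring order: the pyranone is the only ring formed (step 3); the two halves are joined in the final step.

Key step: step 3

Remark on the chemistry: no step creates a stereocentre; the (S)-configured α-carbon of the acyl group is carried through from (S)-2-methylbutanoic acid, and hydroxypyranones are drawn as 4-hydroxy-2-pyranone tautomers.

**Route**

Step 1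
Reactants: 1 pent-2-ynoic acid; 2 potassium methyl malonate
Product: 5 methyl 3-oxohept-4-ynoate, via 1-(pent-2-ynoyl)imidazole 3 (not isolated), via acylmalonate half-ester 4 (not isolated)
Conditions: CDI, THF, 0 °C to rt; then 2, MgCl2, Et3N, MeCN/THF, rt; 1 M HCl work-up
Reagents that add atoms: 1,1'-carbonyldiimidazole, O=C(n1ccnc1)n1ccnc1 (supplies the imidazolyl group of intermediate 3 only; product 5 is built from 1 and 2 alone)
Why: Masamune–Brooks decarboxylative Claisen condensation, in which the magnesium enolate of the malonate half-ester is C-acylated by the acyl imidazolide and the product stays masked as a magnesium chelate (unreactive towards conjugate addition of imidazole) until acid releases it with loss of CO2.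

Step 2
Reactants: 5 methyl 3-oxohept-4-ynoate
Product: 6 methyl (E)-3-methoxyhept-2-en-4-ynoate
Conditions: Cs2CO3, Me2SO4, DMF, 0 °C to rt
Reagents that add atoms: dimethyl sulfate, COS(=O)(=O)OC
Why: O-alkylation of an ambident β-keto ester enolate, where the large non-chelating cesium counter-ion in DMF lets the enolate react from its extended form (the two oxygens turned apart) with the hard electrophile at oxygen, so that OMe ends trans to the ester, giving the (E)-enol ether with ester and alkyne cis, which should also be the more stable isomer.

Step 3
Reactants: 6 methyl (E)-3-methoxyhept-2-en-4-ynoate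
Product: 8 6-ethyl-5-iodo-4-methoxy-2H-pyran-2-one, via dimethoxypyrylium chloride 7 (not isolated)
Conditions: ICl (1.05 equiv), CH2Cl2, −78 to 0 °C, dark; aq. Na2S2O3 work-up
Reagents that add atoms: iodine monochloride, ClI
Why: ICl delivers I+ to the C4≡C5 triple bond and the ester carbonyl oxygen, held cis to the alkyne by the (E)-enol ether, opens the iodonium anti at the ethyl-bearing carbon to give the 2,4-dimethoxypyrylium chloride 7, from which chloride removes the ester O-methyl group (SN2, loss of CH3Cl) to leave the lactone. The closest known reaction type is the electrophilic iodolactonisation of 2-en-4-ynoate esters with cis ester and alkyne, using ICl or I2, to give 5-iodo-2-pyranones. The pyranone ring closes in the 6-endo-dig mode, forming the O1–C6 and C5–I bonds in one operation, and no stereocentre is created. The step needs 6-endo closure to win over 5-exo closure to an iodoalkylidene furanone; this should be secured by the polarisation of the iodonium, since the ethyl-bearing terminus carries positive charge better than the terminus attached to the inductively withdrawing, methoxy-bearing C3, and by the high nucleophilicity of the vinylogous-carbonate carbonyl oxygen. It also needs the alkyne to react before C2 of the push–pull enol ether or C3 of the product is iodinated, which is addressed by one equivalent of ICl at low temperature, C2 being deactivated by the ester. Should chloride instead remove the methyl group on the C4 oxygen, the isomeric 2-methoxy-4-pyranone would converge on the same hydroxypyranone after steps 4 and 5.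

Step 4
Reactants: 8 6-ethyl-5-iodo-4-methoxy-2H-pyran-2-one
Product: 9 6-ethyl-4-methoxy-5-methyl-2H-pyran-2-one
Conditions: MeZnCl (2 M in THF), Pd(PPh3)4 (5 mol%), THF, rt to 50 °C
Reagents that add atoms: methylzinc chloride, C[Zn]Cl
Why: Negishi cross-coupling, in which zerovalent palladium inserts into the C5–I bond, the methyl group (no β-hydrogen) is transferred from zinc and reductive elimination forms C5–CH3, while the lactone and the enol ether are inert to the organozinc reagent.

Step 5
Reactants: 9 6-ethyl-4-methoxy-5-methyl-2H-pyran-2-one
Product: 10 6-ethyl-4-hydroxy-5-methyl-2H-pyran-2-one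
Conditions: 33% HBr in AcOH, 90 °C
Reagents that add atoms: none
Why: Acid-mediated SN2 O-demethylation (HBr ether cleavage), in which protonation of the ring carbonyl turns the 4-methoxy group into the methyl ether of a hydroxypyrylium ion and bromide removes the methyl group as CH3Br, the pyranone ring itself being stable to hot acid.

Step 6
Reactants: 11 (S)-2-methylbutanoic acid
Product: 12 (S)-2-methylbutanoyl chloride
Conditions: (COCl)2 (1.0 equiv), cat. DMF, CH2Cl2, 0 °C to rt; concentrated cold and used crude
Reagents that add atoms: oxalyl chloride, O=C(Cl)C(=O)Cl
Why: Acid chloride formation through the Vilsmeier-type chloroiminium ion runs without base at or below room temperature, so the untouched α-stereocentre should keep its (S) configuration.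

Step 7
Reactants: 12 (S)-2-methylbutanoyl chloride; 13 phloroglucinol
Product: 14 (S)-2-methyl-1-(2,4,6-trihydroxyphenyl)butan-1-one
Conditions: AlCl3 (3.5 equiv), PhNO2/CH2Cl2, 0 °C to rt; ice/aq. HCl
Reagents that add atoms: none
Why: Friedel–Crafts C-acylation of the electron-rich triol (any O-acylated material rearranging to the chelated aryl ketone under AlCl3), run cold so that the acylium ion is captured before it can lose its α-proton to a ketene, which should preserve the (S) centre; the three ring positions are equivalent, so a single ketone results.

Step 8
Reactants: 14 (S)-2-methyl-1-(2,4,6-trihydroxyphenyl)butan-1-one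
Product: 15 (S)-2-methyl-1-[2,4,6-trihydroxy-3-(3-methylbut-2-en-1-yl)phenyl]butan-1-one
Conditions: prenyl bromide (0.9 equiv), DBU (1.0 equiv), THF, 0 °C to rt
Reagents that add atoms: 1-bromo-3-methylbut-2-ene (prenyl bromide), CC(C)=CCBr
Why: C-alkylation of the ambident phenolate of an acylphloroglucinol by an allylic bromide (SN2 at ring carbon via the dienone tautomer), in which the two free ring carbons of 14 are equivalent, a slight deficit of bromide limits double prenylation, and DBU deprotonates the acidic phenol and not the ketone α-carbon, so the stereocentre is not at risk.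

Step 9
Reactants: 10 6-ethyl-4-hydroxy-5-methyl-2H-pyran-2-one; 15 (S)-2-methyl-1-[2,4,6-trihydroxy-3-(3-methylbut-2-en-1-yl)phenyl]butan-1-one
Product: 18 6-ethyl-4-hydroxy-5-methyl-3-{[2,4,6-trihydroxy-3-(3-methylbut-2-en-1-yl)-5-[(2S)-2-methylbutanoyl]phenyl]methyl}-2H-pyran-2-one, via Mannich base 16 (not isolated), via methylidenepyrandione 17 (not isolated)
Conditions: 10, Me2N=CH2+ I− (1.0 equiv), MeCN, rt; then 15, 50 °C
Reagents that add atoms: N,N-dimethylmethyleneiminium iodide (Eschenmoser's salt), C=[N+](C)C.[I-]
Why: Mannich reaction at the nucleophilic C3 of the 4-hydroxypyranone, loss of dimethylamine to the methylidene dione 17 and conjugate (Friedel–Crafts-type) addition of the only free ring carbon of 15 should build the CH2 bridge under near-neutral conditions that spare the prenyl group and the stereocentre; converting 10 fully into 16 before 15 is added guards against the symmetrical bis-pyranone.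

**Compound list**
1 | pent-2-ynoic acid | CCC#CC(=O)O | starting material
2 | potassium methyl malonate | COC(=O)CC(=O)[O-].[K+] | starting material
3 | 1-(pent-2-ynoyl)-1H-imidazole | CCC#CC(=O)n1ccnc1 | intermediate
4 | 2-(methoxycarbonyl)-3-oxohept-4-ynoic acid (present as its magnesium chelate) | CCC#CC(=O)C(C(=O)OC)C(=O)O | intermediate
5 | methyl 3-oxohept-4-ynoate | CCC#CC(=O)CC(=O)OC | intermediate
6 | methyl (E)-3-methoxyhept-2-en-4-ynoate | CCC#C/C(OC)=C\C(=O)OC | intermediate
7 | 6-ethyl-5-iodo-2,4-dimethoxypyrylium chloride | CCc1[o+]c(OC)cc(OC)c1I.[Cl-] | intermediate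
8 | 6-ethyl-5-iodo-4-methoxy-2H-pyran-2-one | CCc1oc(=O)cc(OC)c1I | intermediate
9 | 6-ethyl-4-methoxy-5-methyl-2H-pyran-2-one | CCc1oc(=O)cc(OC)c1C | intermediate
10 | 6-ethyl-4-hydroxy-5-methyl-2H-pyran-2-one | CCc1oc(=O)cc(O)c1C | intermediate
11 | (S)-2-methylbutanoic acid | CC[C@H](C)C(=O)O | starting material
12 | (S)-2-methylbutanoyl chloride | CC[C@H](C)C(=O)Cl | intermediate
13 | phloroglucinol (benzene-1,3,5-triol) | Oc1cc(O)cc(O)c1 | starting material
14 | (S)-2-methyl-1-(2,4,6-trihydroxyphenyl)butan-1-one | CC[C@H](C)C(=O)c1c(O)cc(O)cc1O | intermediate
15 | (S)-2-methyl-1-[2,4,6-trihydroxy-3-(3-methylbut-2-en-1-yl)phenyl]butan-1-one | CC[C@H](C)C(=O)c1c(O)cc(O)c(CC=C(C)C)c1O | intermediate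
16 | 3-[(dimethylamino)methyl]-6-ethyl-4-hydroxy-5-methyl-2H-pyran-2-one hydroiodide | CCc1oc(=O)c(CN(C)C)c(O)c1C.I | intermediate
17 | 6-ethyl-5-methyl-3-methylidene-2H-pyran-2,4(3H)-dione | CCC1=C(C)C(=O)C(=C)C(=O)O1 | intermediate
18 | 6-ethyl-4-hydroxy-5-methyl-3-{[2,4,6-trihydroxy-3-(3-methylbut-2-en-1-yl)-5-[(2S)-2-methylbutanoyl]phenyl]methyl}-2H-pyran-2-one | CCc1oc(=O)c(Cc2c(O)c(CC=C(C)C)c(O)c(C(=O)[C@@H](C)CC)c2O)c(O)c1C | target

**Totals**
Total step count: 9.
Longest linear sequence: 6 steps (steps 1–5 and step 9, from pent-2-ynoic acid).

**Steps most likely to fail**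

Step 3. The ring closure may go in the 5-exo mode onto the inner alkyne carbon, or electrophilic iodination at C2 of the enol ether (or C3 of the product) may compete with activation of the alkyne. The fallback gives up the alkyne and builds the pyranone from a triketide. It sets out from compound 2, which is C-acylated with propanoyl chloride (MgCl2, Et3N, MeCN, then aq. HCl) to give methyl 3-oxopentanoate F1. F1 is deprotonated twice (NaH, then n-BuLi, THF, 0 °C) and acylated at the γ-carbon with N-methoxy-N-methylpropanamide to give methyl 4-methyl-3,5-dioxoheptanoate F2. F2 is enol-lactonised with DBU in refluxing toluene, with loss of methanol. The fallback comes back to the route at compound 10, with the C5 methyl and C6 ethyl groups fixed by the carbon chain.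

Step 2. Methylation at carbon may compete with methylation at oxygen, and the enol ether geometry may not be fully controlled; the (Z) isomer cannot cyclise. The fallback replaces kinetic enolate alkylation by acetalisation and elimination under thermodynamic control. It sets out from compound 5, which with HC(OMe)3 and catalytic TsOH in MeOH should give methyl 3,3-dimethoxyhept-4-ynoate F3. Warming F3 with the acid catalyst while methanol is distilled off should eliminate one methanol and equilibrate the enol ether to the more stable (E) isomer. It comes back at compound 6.

Step 7. Enantiomeric purity may erode through reversible ketene formation from the acylium ion or through Lewis-acid-promoted enolisation of the aryl ketone. The fallback forms the aryl–acyl bond with an organolithium under non-enolising conditions. It sets out from compound 13, which is converted with MOMCl and i-Pr2NEt into 1,3,5-tris(methoxymethoxy)benzene F4. In parallel, compound 11 is coupled with MeNHOMe·HCl (CDI, CH2Cl2) to give (S)-N-methoxy-N,2-dimethylbutanamide F5. F4 is ortho-lithiated (n-BuLi, THF, 0 °C) and added to F5 at −78 °C, which should give (S)-2-methyl-1-[2,4,6-tris(methoxymethoxy)phenyl]butan-1-one F6 through a stable chelated tetrahedral intermediate. Mild acetal cleavage (HCl, MeOH, rt) comes back to the route at compound 14.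

**Further compounds**
F1 | step 3 | methyl 3-oxopentanoate | CCC(=O)CC(=O)OC
F2 | step 3 | methyl 4-methyl-3,5-dioxoheptanoate | CCC(=O)C(C)C(=O)CC(=O)OC
F3 | step 2 | methyl 3,3-dimethoxyhept-4-ynoate | CCC#CC(OC)(OC)CC(=O)OC
F4 | step 7 | 1,3,5-tris(methoxymethoxy)benzene | COCOc1cc(OCOC)cc(OCOC)c1
F5 | step 7 | (S)-N-methoxy-N,2-dimethylbutanamide | CC[C@H](C)C(=O)N(C)OC
F6 | step 7 | (S)-2-methyl-1-[2,4,6-tris(methoxymethoxy)phenyl]butan-1-one | CC[C@H](C)C(=O)c1c(OCOC)cc(OCOC)cc1OCOC
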